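## Retrosynthetic overview

1. PGF1α 19 ⇐ methyl ester 18 ⇐ 11α-boryl ketone 16 (C9=O reduced from the β face, C11–B oxidised) ⇐ cyclopentenone 15 (C9=O, C10=C11; conjugate borylation anti to the C12 chain).
2. 15 ⇐ ring nitroalkene 14 (aerobic Nef reaction with 1,3-transposition) ⇐ nitro alcohol 13 ⇐ enone 12 (reduction at C15) ⇐ aldehyde 10 (Horner–Wadsworth–Emmons olefination, C13=C14).
3. Key disconnection of 10: the C8–C12 and C9–C10 bonds, made together by a domino aminocatalytic Michael/Henry (formal (3+2)) annulation of succinaldehyde 8 (C10–C13) with nitroalkene 6 (C1–C9). This closes the only ring, the cyclopentane C8–C12.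
4. Enabling feature: on the cyclopentane, C9 bears a heteroatom next to the chain-bearing C8, so the C8–C9 edge can be an (E)-nitroalkene. C12 bears C13, which as a formyl group makes C12 an enamine donor. The 1,3-relation of the C9 and C11 oxygens across the C10 methylene lets the Henry oxygen at C10 be traded for the C10=C11 enone.
5. 6 ⇐ methyl 8-oxooctanoate 3 + nitromethane 4 ⇐ cyclooctene 1; 8 ⇐ 2,5-dimethoxytetrahydrofuran 7.

Key step: step 4

Remarks on the chemistry:
- Locants C1–C20 are prostanoid locants (C1 = carboxyl carbon); α is the ring face that carries the C8 chain.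
- Nitro aldol 10 is drawn as the all-trans isomer. The configurations at C9 and C10 have no bearing on the route, since both centres become planar in steps 7 and 8.

## Route

Step 1
Reactants: 1 cyclooctene
Product: 3 methyl 8-oxooctanoate, via methoxy hydroperoxide 2 (not isolated)
Conditions: O3, CH2Cl2/MeOH, NaHCO3, −78 °C; then Ac2O, Et3N, CH2Cl2, 0 °C to rt
Reagents that add atoms: ozone, [O-][O+]=O; methanol, CO
Why: Ozonolysis in methanol traps the carbonyl oxide as the α-methoxy hydroperoxide 2 while the other terminus becomes the aldehyde, and acetylation followed by base-induced fragmentation (Criegee-type dehydration) turns the hydroperoxide into the methyl ester, so the two ends of the symmetrical alkene are differentiated in one flask; no stereocentre is formed.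

Step 2
Reactants: 3 methyl 8-oxooctanoate; 4 nitromethane
Product: 6 methyl (E)-9-nitronon-8-enoate, via nitro alcohol 5 (not isolated)
Conditions: MeNO2 (excess), KOtBu (cat.), THF/t-BuOH, 0 °C; evaporate; then MsCl, Et3N, CH2Cl2, −20 to 0 °C
Reagents that add atoms: none
Why: A Henry reaction followed by mesylation and E1cB elimination should give the conjugated nitroalkene as the thermodynamically preferred E isomer; the methyl ester is inert to catalytic alkoxide in the cold.

Step 3
Reactants: 7 2,5-dimethoxytetrahydrofuran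
Product: 8 succinaldehyde (butanedial)
Conditions: H2O, 90 °C; MeOH distilled off; extraction into CH2Cl2; used freshly distilled
Reagents that add atoms: water, O
Why: Hydrolysis of the cyclic bis-acetal liberates the dialdehyde, which is used at once because it oligomerises on standing.

Step 4
Reactants: 8 succinaldehyde; 6 methyl (E)-9-nitronon-8-enoate
Product: 10 methyl 7-[(1R,2S,3S,5S)-5-formyl-3-hydroxy-2-nitrocyclopentyl]heptanoate, via syn Michael adduct 9 (not isolated)
Conditions: (S)-2-[diphenyl(trimethylsilyloxy)methyl]pyrrolidine (10 mol %), 4-nitrophenol (10 mol %), 8 in excess, MeCN, 0 °C to rt; then iPr2NEt, 0 °C; crude 10 used directly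
Reagents that add atoms: none
Why: The pyrrolidine catalyst condenses with one formyl group of 8 to an E-enamine whose α-carbon (C12) adds to the β-carbon (C8) of nitroalkene 6 on the enamine face not covered by the diphenyl(silyloxy)methyl group, and after hydrolysis of the iminium ion to 9 the amine base generates the C9 nitronate, which attacks the remaining formyl carbon (C10). The closest known reaction type is the diarylprolinol silyl ether-catalysed Michael addition of aldehydes to nitroalkenes followed by an intramolecular Henry reaction, a domino formal (3+2) annulation. The cyclopentane C8–C12 is closed by 5-exo-trig addition of the nitronate carbon to the aldehyde. C8 should be fixed as R by the catalyst in the acyclic synclinal Michael transition state; C12 is first formed syn to C8 but, being α to the formyl group, should equilibrate under the amine base to the more stable arrangement with the formyl group trans to the C8 chain, so that the non-epimerisable C8 centre dictates the absolute configuration of the ring; C9 and C10 should settle under the reversible Henry conditions in the all-trans arrangement and are planarised later. The step needs enantiofacial control at C8 and cross-selectivity over self-aldolisation of 8: the first is secured by the catalyst, the second by the higher electrophilicity of the nitroalkene toward the enamine, while the single nitronate carbon and the single remaining formyl group can only close a five-membered ring.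

Step 5
Reactants: 10 methyl 7-[(1R,2S,3S,5S)-5-formyl-3-hydroxy-2-nitrocyclopentyl]heptanoate; 11 dimethyl (2-oxoheptyl)phosphonate
Product: 12 methyl 7-[(1R,2S,3S,5R)-3-hydroxy-2-nitro-5-[(1E)-3-oxooct-1-en-1-yl]cyclopentyl]heptanoate
Conditions: LiCl, iPr2NEt, MeCN, 0 °C to rt
Reagents that add atoms: none
Why: The Horner–Wadsworth–Emmons olefination under mild amine/LiCl (Masamune–Roush) conditions should give the E-enone (C13=C14) without retro-Henry cleavage, and C12 already sits in its thermodynamically preferred trans arrangement.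

Step 6
Reactants: 12 methyl 7-[(1R,2S,3S,5R)-3-hydroxy-2-nitro-5-[(1E)-3-oxooct-1-en-1-yl]cyclopentyl]heptanoate
Product: 13 methyl 7-[(1R,2S,3S,5R)-3-hydroxy-5-[(1E,3S)-3-hydroxyoct-1-en-1-yl]-2-nitrocyclopentyl]heptanoate
Conditions: (R)-B-methyl oxazaborolidine from (R)-diphenylprolinol (CBS catalyst, 20 mol %), catecholborane (3 equiv), toluene, −78 °C; then MeOH, aqueous work-up
Reagents that add atoms: none
Why: In the CBS reduction the (R)-oxazaborolidine binds the ketone with the alkenyl group as the large substituent and delivers hydride 1,2 to give the 15S allylic alcohol under reagent control, the ring stereocentres being too remote to interfere; nitro group and ester are inert to catecholborane in the cold.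

Step 7
Reactants: 13 methyl 7-[(1R,2S,3S,5R)-3-hydroxy-5-[(1E,3S)-3-hydroxyoct-1-en-1-yl]-2-nitrocyclopentyl]heptanoate
Product: 14 methyl 7-[(1R,5R)-5-[(1E,3S)-3-hydroxyoct-1-en-1-yl]-2-nitrocyclopent-2-en-1-yl]heptanoate
Conditions: Al2O3 (acidic, activated), ClCH2CH2Cl, 60 °C
Reagents that add atoms: none
Why: Dehydration of the β-nitro alcohol on alumina (E1cB through the nitronate) should give the conjugated ring nitroalkene C9=C10 and erase the C9 and C10 stereocentres, while the C15 alcohol, which has no acidifying group next to it, stays.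

Step 8
Reactants: 14 methyl 7-[(1R,5R)-5-[(1E,3S)-3-hydroxyoct-1-en-1-yl]-2-nitrocyclopent-2-en-1-yl]heptanoate
Product: 15 methyl 7-[(1R,2S)-2-[(1E,3S)-3-hydroxyoct-1-en-1-yl]-5-oxocyclopent-3-en-1-yl]heptanoate (PGA1 methyl ester)
Conditions: DABCO, O2 (1 atm), MeCN, 0 °C to rt
Reagents that add atoms: dioxygen, O=O
Why: In this base-mediated aerobic Nef reaction DABCO removes the γ-proton at C11 (the only position that gives a conjugated allyl nitronate), and oxygenation at C9 with loss of nitrite should give the C9 ketone with the double bond moved to C10=C11; C8 and C12 are not touched.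

Step 9
Reactants: 15 methyl 7-[(1R,2S)-2-[(1E,3S)-3-hydroxyoct-1-en-1-yl]-5-oxocyclopent-3-en-1-yl]heptanoate
Product: 16 methyl 7-[(1R,2R,3R)-2-[(1E,3S)-3-hydroxyoct-1-en-1-yl]-5-oxo-3-(4,4,5,5-tetramethyl-1,3,2-dioxaborolan-2-yl)cyclopentyl]heptanoate
Conditions: CuCl (5 mol %), DPEphos (5 mol %), NaOtBu (10 mol %), B2pin2, MeOH (2 equiv), THF, 0 °C to rt
Reagents that add atoms: bis(pinacolato)diboron, CC1(C)OB(OC1(C)C)B1OC(C)(C)C(C)(C)O1
Why: In the copper-catalysed conjugate borylation of an enone the boryl–copper species (monovalent copper) should add to C11 on the α face, anti to the adjacent C12 side chain as in other 1,4-additions to 4-substituted cyclopentenones, and methanol protonates the copper enolate; the isolated C13=C14 alkene and the free alcohol are inert.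

Step 10
Reactants: 16 methyl 7-[(1R,2R,3R)-2-[(1E,3S)-3-hydroxyoct-1-en-1-yl]-5-oxo-3-(4,4,5,5-tetramethyl-1,3,2-dioxaborolan-2-yl)cyclopentyl]heptanoate
Product: 18 methyl 7-[(1R,2R,3R,5S)-3,5-dihydroxy-2-[(1E,3S)-3-hydroxyoct-1-en-1-yl]cyclopentyl]heptanoate (PGF1α methyl ester), via boryl alcohol 17 (not isolated)
Conditions: LiBH(s-Bu)3 (L-Selectride, 2.5 equiv), THF, −78 °C; then NaBO3·4H2O, THF/H2O, 0 °C to rt
Reagents that add atoms: sodium perborate, [Na+].[O-]OB=O
Why: The bulky trialkylborohydride should attack the C9 carbonyl from the β face, opposite to the adjacent C8 chain and the 11α-boryl group, to give the 9α alcohol (the selectivity of PGE-to-PGF reductions), and perborate oxidation converts C11–B into C11–OH with retention, so the cis-1,3-diol results; the methyl ester survives the cold hydride and the mild oxidant.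

Step 11
Reactants: 18 methyl 7-[(1R,2R,3R,5S)-3,5-dihydroxy-2-[(1E,3S)-3-hydroxyoct-1-en-1-yl]cyclopentyl]heptanoate
Product: 19 7-[(1R,2R,3R,5S)-3,5-dihydroxy-2-[(1E,3S)-3-hydroxyoct-1-en-1-yl]cyclopentyl]heptanoic acid (PGF1α)
Conditions: LiOH·H2O, THF/MeOH/H2O, 0 °C to rt; then dilute HCl to pH 4
Reagents that add atoms: lithium hydroxide, [Li+].[OH-]
Why: Saponification of the methyl ester; the triol of the F series has no β-hydroxy ketone and should tolerate aqueous base without elimination or epimerisation.

## Compound list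

1 | cyclooctene | C1=CCCCCCC1 | starting material
2 | 8-hydroperoxy-8-methoxyoctanal | O=CCCCCCCC(OC)OO | intermediate
3 | methyl 8-oxooctanoate | O=CCCCCCCC(=O)OC | intermediate
4 | nitromethane | C[N+](=O)[O-] | starting material
5 | methyl 8-hydroxy-9-nitrononanoate (racemic) | COC(=O)CCCCCCC(O)C[N+](=O)[O-] | intermediate
6 | methyl (E)-9-nitronon-8-enoate | COC(=O)CCCCCC/C=C/[N+](=O)[O-] | intermediate
7 | 2,5-dimethoxytetrahydrofuran | COC1CCC(OC)O1 | starting material
8 | succinaldehyde | O=CCCC=O | intermediate
9 | methyl (8R,9R)-9-formyl-8-(nitromethyl)-11-oxoundecanoate | O=C[C@H](CC=O)[C@@H](CCCCCCC(=O)OC)C[N+](=O)[O-] | intermediate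
10 | methyl 7-[(1R,2S,3S,5S)-5-formyl-3-hydroxy-2-nitrocyclopentyl]heptanoate | O=C[C@@H]1[C@@H](CCCCCCC(=O)OC)[C@H]([N+](=O)[O-])[C@@H](O)C1 | intermediate
11 | dimethyl (2-oxoheptyl)phosphonate | CCCCCC(=O)CP(=O)(OC)OC | starting material
12 | methyl 7-[(1R,2S,3S,5R)-3-hydroxy-2-nitro-5-[(1E)-3-oxooct-1-en-1-yl]cyclopentyl]heptanoate | CCCCCC(=O)/C=C/[C@@H]1[C@@H](CCCCCCC(=O)OC)[C@H]([N+](=O)[O-])[C@@H](O)C1 | intermediate
13 | methyl 7-[(1R,2S,3S,5R)-3-hydroxy-5-[(1E,3S)-3-hydroxyoct-1-en-1-yl]-2-nitrocyclopentyl]heptanoate | CCCCC[C@H](O)/C=C/[C@@H]1[C@@H](CCCCCCC(=O)OC)[C@H]([N+](=O)[O-])[C@@H](O)C1 | intermediate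
14 | methyl 7-[(1R,5R)-5-[(1E,3S)-3-hydroxyoct-1-en-1-yl]-2-nitrocyclopent-2-en-1-yl]heptanoate | CCCCC[C@H](O)/C=C/[C@@H]1[C@@H](CCCCCCC(=O)OC)C([N+](=O)[O-])=CC1 | intermediate
15 | methyl 7-[(1R,2S)-2-[(1E,3S)-3-hydroxyoct-1-en-1-yl]-5-oxocyclopent-3-en-1-yl]heptanoate (PGA1 methyl ester) | CCCCC[C@H](O)/C=C/[C@@H]1[C@@H](CCCCCCC(=O)OC)C(=O)C=C1 | intermediate
16 | methyl 7-[(1R,2R,3R)-2-[(1E,3S)-3-hydroxyoct-1-en-1-yl]-5-oxo-3-(4,4,5,5-tetramethyl-1,3,2-dioxaborolan-2-yl)cyclopentyl]heptanoate | CCCCC[C@H](O)/C=C/[C@@H]1[C@@H](CCCCCCC(=O)OC)C(=O)C[C@H]1B1OC(C)(C)C(C)(C)O1 | intermediate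
17 | methyl 7-[(1R,2R,3R,5S)-5-hydroxy-2-[(1E,3S)-3-hydroxyoct-1-en-1-yl]-3-(4,4,5,5-tetramethyl-1,3,2-dioxaborolan-2-yl)cyclopentyl]heptanoate (present as its lithium alkoxide) | CCCCC[C@H](O)/C=C/[C@@H]1[C@@H](CCCCCCC(=O)OC)[C@@H](O)C[C@H]1B1OC(C)(C)C(C)(C)O1 | intermediate
18 | methyl 7-[(1R,2R,3R,5S)-3,5-dihydroxy-2-[(1E,3S)-3-hydroxyoct-1-en-1-yl]cyclopentyl]heptanoate (PGF1α methyl ester) | CCCCC[C@H](O)/C=C/[C@@H]1[C@@H](CCCCCCC(=O)OC)[C@@H](O)C[C@H]1O | intermediate
19 | 7-[(1R,2R,3R,5S)-3,5-dihydroxy-2-[(1E,3S)-3-hydroxyoct-1-en-1-yl]cyclopentyl]heptanoic acid (PGF1α) | CCCCC[C@H](O)/C=C/[C@@H]1[C@@H](CCCCCCC(=O)O)[C@@H](O)C[C@H]1O | target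

## Step count and risks

Total step count: 11. Longest linear sequence: 10 steps (steps 1, 2 and 4 to 11); step 3 is a one-step branch.

Steps most likely to fail:

**Step 4 (key step).** Self-aldolisation and oligomerisation of succinaldehyde may outrun the cross-Michael addition, or epimerisation at C12 may stay incomplete, so that ring closure gives mixtures at C12. Fallback: the two bonds are made in separate operations with one aldehyde masked. Setting out from 6, the same aminocatalyst is used with commercially available 4,4-dimethoxybutanal, which can form only one enamine and cannot oligomerise. This should give the acetal-protected Michael adduct methyl (8R,9R)-9-formyl-11,11-dimethoxy-8-(nitromethyl)undecanoate F1. Mild aqueous acid (CF3CO2H, H2O, CH2Cl2, 0 °C) then unmasks dialdehyde 9, and separate treatment with iPr2NEt in MeCN effects epimerisation at C12 and the Henry closure. The fallback comes back to the route at 10.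

**Step 8.** The amine base may move the ring double bond into the C8–C12 position (the tetrasubstituted, more stable enone), or γ-deprotonation and oxygenation may be slow and let the nitroalkene polymerise. Fallback: the nitro group is removed by substitution chemistry instead of oxidation of a nitronate. Setting out from 14, nucleophilic epoxidation (t-BuOOH, DBU, CH2Cl2, 0 °C) should give the α-nitro epoxide methyl 7-[(2R,3R)-3-[(1E,3S)-3-hydroxyoct-1-en-1-yl]-1-nitro-6-oxabicyclo[3.1.0]hexan-2-yl]heptanoate F2 (epoxide face of no consequence). Opening with LiBr in THF at C10, with loss of nitrite, should give the α-bromo ketone methyl 7-[(1R,5R)-3-bromo-5-[(1E,3S)-3-hydroxyoct-1-en-1-yl]-2-oxocyclopentyl]heptanoate F3. Dehydrobromination (Li2CO3, LiBr, DMF, 80 °C) can only involve the C11 hydrogens. The fallback comes back to the route at 15.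

**Step 9.** The alkoxide/copper medium may isomerise the base-sensitive cyclopentenone, facial selectivity at C11 may be insufficient, or the β-boryl ketone may protodeboronate. Fallback: the C11 oxygen is introduced as an epoxide and the C9 ketone is reduced on a silyl-protected substrate. Setting out from 15, nucleophilic epoxidation (H2O2, NaOH, MeOH, −40 °C) should give methyl (13E,15S)-10α,11α-epoxy-15-hydroxy-9-oxoprost-13-en-1-oate F4. Reductive opening at C10 (Zn, NH4Cl, EtOH/H2O) should give PGE1 methyl ester F5, and silylation (TBSCl, imidazole, DMF) its 11,15-bis(tert-butyldimethylsilyl) ether F6. Reduction with LiBH(s-Bu)3 at −78 °C should give the 9α alcohol, the 11,15-bis(tert-butyldimethylsilyl) ether of PGF1α methyl ester F7. Desilylation with HF·pyridine in MeCN brings the fallback back to the route at 18.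

## Further compounds

F1 | step 4 | methyl (8R,9R)-9-formyl-11,11-dimethoxy-8-(nitromethyl)undecanoate | O=C[C@H](CC(OC)OC)[C@@H](CCCCCCC(=O)OC)C[N+](=O)[O-]
F2 | step 8 | methyl 7-[(2R,3R)-3-[(1E,3S)-3-hydroxyoct-1-en-1-yl]-1-nitro-6-oxabicyclo[3.1.0]hexan-2-yl]heptanoate (epoxide face not defined) | CCCCC[C@H](O)/C=C/[C@@H]1[C@@H](CCCCCCC(=O)OC)C2([N+](=O)[O-])OC2C1
F3 | step 8 | methyl 7-[(1R,5R)-3-bromo-5-[(1E,3S)-3-hydroxyoct-1-en-1-yl]-2-oxocyclopentyl]heptanoate (C–Br centre not defined) | CCCCC[C@H](O)/C=C/[C@@H]1[C@@H](CCCCCCC(=O)OC)C(=O)C(Br)C1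
F4 | step 9 | methyl (13E,15S)-10α,11α-epoxy-15-hydroxy-9-oxoprost-13-en-1-oate | CCCCC[C@H](O)/C=C/[C@@H]1[C@@H](CCCCCCC(=O)OC)C(=O)[C@H]2O[C@@H]12
F5 | step 9 | PGE1 methyl ester, methyl (11α,13E,15S)-11,15-dihydroxy-9-oxoprost-13-en-1-oate | CCCCC[C@H](O)/C=C/[C@@H]1[C@@H](CCCCCCC(=O)OC)C(=O)C[C@H]1O
F6 | step 9 | 11,15-bis(tert-butyldimethylsilyl) ether of PGE1 methyl ester | CCCCC[C@H](O[Si](C)(C)C(C)(C)C)/C=C/[C@@H]1[C@@H](CCCCCCC(=O)OC)C(=O)C[C@H]1O[Si](C)(C)C(C)(C)C
F7 | step 9 | 11,15-bis(tert-butyldimethylsilyl) ether of PGF1α methyl ester | CCCCC[C@H](O[Si](C)(C)C(C)(C)C)/C=C/[C@@H]1[C@@H](CCCCCCC(=O)OC)[C@@H](O)C[C@H]1O[Si](C)(C)C(C)(C)C
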